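**Assumption (one line):** (S)-4-hydroxymandelic acid is purchasable as a single enantiomer. The two 3-bromo-4-hydroxyphenyl groups are identical, so both come from one aldehyde.

## Retrosynthetic overview
1. Target ⇐ global desilylation of the protected butenolide **14**; the C=C of the butenolide comes from dehydration of the 4-hydroxy-5-(Z)-arylidene lactone **13**.
2. **13** ⇐ Au-catalysed 5-exo-dig lactonisation of the t-Bu ester alkyne **12**. This is the only ring formed, and it also sets the Z-arylidene.
3. **12** ⇐ ester-enolate 1,2-aldol of **6** with the diaryl ynone **11** (forms C3–C4).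
4. **6** ⇐ photochemical Wolff rearrangement (Arndt–Eistert) of diazoketone **5**. This forms the C(carbinol)–C3 bond with retention, so the stereocentre comes from (S)-4-hydroxymandelic acid **1**.
5. Ring A comes from the bromination and O-methylation of **1**; rings B and C come from 3-bromo-4-hydroxybenzaldehyde **7**.

## Route

**Step 1**
Reactants: 1 (S)-4-hydroxymandelic acid
Product: 2 (S)-3,5-dibromo-4-hydroxymandelic acid
Conditions: Br2 (2.1 equiv), AcOH, 15 °C → rt
Reagents that add atoms: Br2 (BrBr)
Why: Electrophilic aromatic bromination goes ortho to the phenol OH. The stereocentre is not touched.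

**Step 2**
Reactants: 2
Product: 3 (S)-3,5-dibromo-4-methoxymandelic acid
Conditions: Me2SO4 (1.2 equiv), NaOH (2.5 equiv), H2O, 0 °C → rt
Reagents that add atoms: Me2SO4 (COS(=O)(=O)OC)
Why: The 2,6-dibromophenoxide (pKa ≈ 7) is selectively O-methylated (Williamson). The carboxylate and benzylic OH are not alkylated, and the α-H of a carboxylate is not acidic, so there is no racemisation.

**Step 3**
Reactants: 3
Product: 4 (S)-2-(TBS-oxy)-2-(3,5-dibromo-4-methoxyphenyl)acetic acid
Conditions: TBSCl (2.5 equiv), imidazole (5 equiv), DMF, rt; then aq. citric acid/THF workup to cleave the silyl ester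
Reagents that add atoms: TBSCl (CC(C)(C)[Si](C)(C)Cl)
Why: Silylation protects the secondary OH. The labile TBS ester is hydrolysed on workup, leaving the free acid. The stereocentre is unchanged.

**Step 4**
Reactants: 4
Product: 5 (S)-1-diazo-3-(TBS-oxy)-3-(3,5-dibromo-4-methoxyphenyl)propan-2-one
Conditions: i-BuOCOCl, NMM, THF, −15 °C; then CH2N2 (Et2O, flow-generated), 0 °C → rt
Reagents that add atoms: CH2N2 (C=[N+]=[N-])
Why: The mixed anhydride is acylated by diazomethane (Arndt–Eistert diazoketone formation). The low-temperature mixed anhydride avoids ketene formation and racemisation.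

**Step 5**
Reactants: 5
Product: 6 tert-butyl (R)-3-(TBS-oxy)-3-(3,5-dibromo-4-methoxyphenyl)propanoate
Conditions: hν (365 nm LEDs, FEP flow reactor), t-BuOH/THF 1:1, 20 °C
Reagents that add atoms: t-BuOH (CC(C)(C)O)
Why: Photochemical Wolff rearrangement. The benzylic carbinol carbon migrates to the carbene carbon with retention, forming the key C–C bond, and the ketene is trapped by t-BuOH as the t-Bu ester. The descriptor changes from S to R only because CIP priorities change; the spatial arrangement is unchanged. 365 nm avoids C–Br photolysis.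

**Step 6**
Reactants: 7 3-bromo-4-hydroxybenzaldehyde
Product: 8 3-bromo-4-(TIPS-oxy)benzaldehyde
Conditions: TIPSCl, imidazole, DMF, rt
Reagents that add atoms: TIPSCl (CC(C)[Si](Cl)(C(C)C)C(C)C)
Why: Silyl protection of the phenol, with a TIPS group that survives LDA and K2CO3/MeOH.

**Step 7**
Reactants: 8
Product: 9 (2-bromo-4-ethynylphenoxy)triisopropylsilane
Conditions: Ohira–Bestmann reagent, K2CO3, MeOH, rt
Reagents that add atoms: dimethyl (1-diazo-2-oxopropyl)phosphonate (COP(=O)(OC)C(=[N+]=[N-])C(C)=O)
Why: Seyferth–Gilbert/Ohira–Bestmann one-carbon homologation of the aldehyde to the terminal alkyne. The TIPS aryl ether tolerates K2CO3/MeOH.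

**Step 8**
Reactants: 9, 8
Product: 10 1,3-bis[3-bromo-4-(TIPS-oxy)phenyl]prop-2-yn-1-ol
Conditions: EtMgBr (1.0 equiv), THF, 0 °C (formation of alkynyl-MgBr); then 8, 0 °C → rt
Reagents that add atoms: none (EtMgBr only deprotonates)
Why: Alkynyl Grignard 1,2-addition to the aldehyde. EtMgBr does not exchange the aryl bromides at this temperature.

**Step 9**
Reactants: 10
Product: 11 1,3-bis[3-bromo-4-(TIPS-oxy)phenyl]prop-2-yn-1-one
Conditions: Dess–Martin periodinane, NaHCO3, CH2Cl2, rt
Reagents that add atoms: none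
Why: Oxidation of the propargylic alcohol to the ynone. No stereocentre is involved.

**Step 10**
Reactants: 6, 11
Product: 12 tert-butyl 2-[(R)-(TBS-oxy)(3,5-dibromo-4-methoxyphenyl)methyl]-3-hydroxy-3,5-bis[3-bromo-4-(TIPS-oxy)phenyl]pent-4-ynoate (mixture of C2/C3 diastereomers)
Conditions: LDA (1.05 equiv), THF, −78 °C, 30 min; then 11, −78 °C, 1 h; cold aq. NH4Cl quench
Reagents that add atoms: none
Why: Ester-enolate aldol (1,2-addition to the ynone carbonyl) forms C3–C4. The two new stereocentres are destroyed later by dehydration. The carbinol centre is β, not α, to the ester and is not epimerised; −78 °C prevents β-elimination of OTBS.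

**Step 11**
Reactants: 12
Product: 13 (5Z)-3-[(R)-(TBS-oxy)(3,5-dibromo-4-methoxyphenyl)methyl]-4-hydroxy-4-[3-bromo-4-(TIPS-oxy)phenyl]-5-[3-bromo-4-(TIPS-oxy)benzylidene]dihydrofuran-2(3H)-one
Conditions: Ph3PAuNTf2 (5 mol %), DCE, 40 °C
Reagents that add atoms: none (loses isobutene)
Why: Proposed new method: Au(I) π-activates the internal alkyne. The t-Bu ester carbonyl oxygen attacks 5-exo-dig, anti to gold, and the oxocarbenium loses t-Bu⁺ as isobutene, so the lactone closes under neutral conditions without ester hydrolysis. Anti oxyauration followed by protodeauration puts the aryl cis to O1, giving the Z-arylidene. The closest known reactions are Au/Ag cyclisation of t-Bu 2-alkynylbenzoates to isocoumarins and of 4-alkynoic acids to γ-alkylidene lactones. The new feature is the substrate class: a β-hydroxy-γ,δ-alkynyl t-Bu ester with a tertiary benzylic propargylic OH.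

**Step 12**
Reactants: 13
Product: 14 protected target, (Z)-butenolide with OTBS at the carbinol and two TIPS aryl ethers
Conditions: MsCl (1.5 equiv), Et3N (4 equiv), CH2Cl2, 0 °C → rt
Reagents that add atoms: none (Ms leaves as MsOH)
Why: The tertiary, doubly benzylic/allylic alcohol is mesylated and undergoes E1cB/E1 loss of MsOH with the acidic C3–H, forming the C3=C4 butenolide alkene. OMs leaves far more readily than the carbinol OTBS, and the carbinol centre is untouched. The Z-arylidene is thermodynamically preferred.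

**Step 13**
Reactants: 14
Product: 15 target
Conditions: TBAF (6 equiv), AcOH (6 equiv), THF, 0 °C → rt, dark
Reagents that add atoms: none
Why: Fluoride removes the TBS and both TIPS groups in one step. AcOH buffering protects the lactone and prevents base-induced epimerisation or elimination.

## Compound list
1 | (S)-4-hydroxymandelic acid | Oc1ccc(cc1)[C@H](O)C(=O)O | starting material
2 | (S)-3,5-dibromo-4-hydroxymandelic acid | Oc1c(Br)cc([C@H](O)C(=O)O)cc1Br | intermediate
3 | (S)-3,5-dibromo-4-methoxymandelic acid | COc1c(Br)cc([C@H](O)C(=O)O)cc1Br | intermediate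
4 | (S)-2-(TBS-oxy)-2-(3,5-dibromo-4-methoxyphenyl)acetic acid | COc1c(Br)cc([C@H](O[Si](C)(C)C(C)(C)C)C(=O)O)cc1Br | intermediate
5 | (S)-1-diazo-3-(TBS-oxy)-3-(3,5-dibromo-4-methoxyphenyl)propan-2-one | COc1c(Br)cc([C@H](O[Si](C)(C)C(C)(C)C)C(=O)C=[N+]=[N-])cc1Br | intermediate
6 | tert-butyl (R)-3-(TBS-oxy)-3-(3,5-dibromo-4-methoxyphenyl)propanoate | COc1c(Br)cc([C@H](O[Si](C)(C)C(C)(C)C)CC(=O)OC(C)(C)C)cc1Br | intermediate
7 | 3-bromo-4-hydroxybenzaldehyde | O=Cc1ccc(O)c(Br)c1 | starting material
8 | 3-bromo-4-(TIPS-oxy)benzaldehyde | O=Cc1ccc(O[Si](C(C)C)(C(C)C)C(C)C)c(Br)c1 | intermediate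
9 | (2-bromo-4-ethynylphenoxy)triisopropylsilane | C#Cc1ccc(O[Si](C(C)C)(C(C)C)C(C)C)c(Br)c1 | intermediate
10 | 1,3-bis[3-bromo-4-(TIPS-oxy)phenyl]prop-2-yn-1-ol | OC(C#Cc1ccc(O[Si](C(C)C)(C(C)C)C(C)C)c(Br)c1)c1ccc(O[Si](C(C)C)(C(C)C)C(C)C)c(Br)c1 | intermediate
11 | 1,3-bis[3-bromo-4-(TIPS-oxy)phenyl]prop-2-yn-1-one | O=C(C#Cc1ccc(O[Si](C(C)C)(C(C)C)C(C)C)c(Br)c1)c1ccc(O[Si](C(C)C)(C(C)C)C(C)C)c(Br)c1 | intermediate
12 | aldol adduct (t-Bu ester, tertiary propargylic alcohol) | COc1c(Br)cc([C@H](O[Si](C)(C)C(C)(C)C)C(C(=O)OC(C)(C)C)C(O)(C#Cc2ccc(O[Si](C(C)C)(C(C)C)C(C)C)c(Br)c2)c2ccc(O[Si](C(C)C)(C(C)C)C(C)C)c(Br)c2)cc1Br | intermediate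
13 | (5Z)-4-hydroxy-5-arylidene lactone | COc1c(Br)cc([C@H](O[Si](C)(C)C(C)(C)C)C2C(O)(c3ccc(O[Si](C(C)C)(C(C)C)C(C)C)c(Br)c3)/C(=C/c3ccc(O[Si](C(C)C)(C(C)C)C(C)C)c(Br)c3)OC2=O)cc1Br | intermediate
14 | protected butenolide | COc1c(Br)cc([C@H](O[Si](C)(C)C(C)(C)C)C2=C(c3ccc(O[Si](C(C)C)(C(C)C)C(C)C)c(Br)c3)/C(=C/c3ccc(O[Si](C(C)C)(C(C)C)C(C)C)c(Br)c3)OC2=O)cc1Br | intermediate
15 | target CID71459453 | COc1c(Br)cc([C@H](O)C2=C(c3ccc(O)c(Br)c3)/C(=C/c3ccc(O)c(Br)c3)OC2=O)cc1Br | target

## Totals
- Total steps: 13 (9 on the mandelic branch and convergent sequence, 4 on the ynone branch).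
- Longest linear sequence: 9 steps (1 → 2 → 3 → 4 → 5 → 6 → 12 → 13 → 14 → 15, counting the final three steps after the coupling).

## Three steps most likely to fail
1. **Step 11 (proposed new Au cyclisation).** Au can divert the tertiary propargylic alcohol into Meyer–Schuster or ionisation products, or close 6-endo at the aryl-bearing alkyne carbon.
   - Fallback: a different approach. Use the ester enolate of 6 in an aldol with 2-(TIPS-oxy)-1-[3-bromo-4-(TIPS-oxy)phenyl]ethanone. Lactonise to the C5-H2 4-aryl lactone, dehydrate it, then install the arylidene by classical base-mediated Knoevenagel condensation with 8, as in known rubrolide syntheses.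
2. **Step 10 (aldol).** The hindered t-Bu ester enolate adds slowly to a deactivated, electron-rich ynone. Retro-aldol, or β-elimination of OTBS, can compete.
   - Fallback: Claisen acylation of the Li enolate of 6 with the 3-bromo-4-(TIPS-oxy)benzoyl Weinreb amide to give a β-keto ester. Then add ArC≡CMgBr (from 9) to the ketone to reach the same intermediate 12.
3. **Step 5 (Wolff).** t-BuOH traps the ketene slowly, so dimerisation, O–H insertion and partial racemisation are possible.
   - Fallback: a metal-catalysed Wolff (AgOBz, Et3N, t-BuOH, sonication). Alternatively, replace the homologation with a Kowalski ynolate ester homologation of the corresponding methyl ester.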